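**Retrosynthetic overview**
1. The core is numbered as 3,7-dioxabicyclo[3.3.0]octane. C2 bears the phenolic aryl and C6 the trimethoxyphenyl; ring A = C1–C2–O3–C4–C5 and ring B = C5–C6–O7–C8–C1. The SMILES reads (1S,2R,5S,6R), cis-fused, with both aryl groups exo (cis to H1/H5).
2. Feature exploited: ring A is the three-atom chain C2(aryl)–O3–C4H2 clamped across the C1–C5 bond. It is therefore the carbonyl ylide of protected syringaldehyde added to a C1=C5 alkene of ring B. Raising C8 to a lactone carbonyl turns that alkene into an electron-poor butenolide.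
3. Disconnections, backwards: ArO–Ts cleavage; C8H2 from the lactol and the lactol from the lactone; then C1–C2 and C4–C5 together by (3+2) cycloaddition. This leads to (R)-5-(3,4,5-trimethoxyphenyl)butenolide and an aryl(chloro)methyl (trimethylsilyl)methyl ether.
4. The butenolide comes from ring-closing metathesis of the (R)-acrylate delivered by lipase resolution of the vinyl carbinol. The chloro ether comes from the bis(silylmethyl) acetal of O-tosylsyringaldehyde and AcCl.
5. Ring order: B (step 3), then A (step 7), with C6 directing C5, C1 and C2. No acid equilibration of the benzylic centres is planned, because exo and endo aryl isomers of this skeleton lie close in energy and C6 would be drawn in as well.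

Key step: step 7

Remark: chloro ether 11 is moisture-sensitive, so it is freed from volatiles and carried into step 7 as the crude residue.

**Step 1**
Reactants: 1 3,4,5-trimethoxybenzaldehyde; 2 vinylmagnesium bromide
Product: 3 rac-1-(3,4,5-trimethoxyphenyl)prop-2-en-1-ol
Conditions: THF, 0 °C; sat. aq NH4Cl
Reagents that add atoms: none
Why: Grignard 1,2-addition to a non-enolisable aryl aldehyde, in which the carbinol centre forms as a racemate that is sorted in step 2.

**Step 2**
Reactants: 3 rac-1-(3,4,5-trimethoxyphenyl)prop-2-en-1-ol; 4 vinyl acrylate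
Product: 5 (1R)-1-(3,4,5-trimethoxyphenyl)prop-2-en-1-yl prop-2-enoate
Conditions: Novozym 435 (immobilised Candida antarctica lipase B), 4 (1 equiv), BHT (trace), MTBE, 30 °C, stopped near 45% conversion; chromatography on Et3N-deactivated silica
Reagents that add atoms: none
Why: Lipase-catalysed kinetic resolution by irreversible transesterification with an enol ester, in which the Kazlauskas rule (aryl large, vinyl medium) predicts fast acylation of the (R)-alcohol, so that C6 of the target is fixed and the acryloyl group for step 3 is installed in one operation while the (S)-alcohol stays behind.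

**Step 3**
Reactants: 5 (1R)-1-(3,4,5-trimethoxyphenyl)prop-2-en-1-yl prop-2-enoate
Product: 6 (5R)-5-(3,4,5-trimethoxyphenyl)furan-2(5H)-one
Conditions: second-generation Grubbs catalyst RuCl2(=CHPh)(PCy3)(H2IMes) (5 mol %), CH2Cl2 (0.01 M), reflux
Reagents that add atoms: none
Why: Ring-closing metathesis of an allyl acrylate to a butenolide closes ring B under neutral conditions, so the base-sensitive C6–H stereocentre is not touched.

**Step 4**
Reactants: 7 syringaldehyde
Product: 8 4-formyl-2,6-dimethoxyphenyl 4-methylbenzenesulfonate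
Conditions: TsCl, Et3N, DMAP (5 mol %), CH2Cl2, 0 °C to rt
Reagents that add atoms: p-toluenesulfonyl chloride, Cc1ccc(cc1)S(=O)(=O)Cl
Why: Phenol sulfonylation gives a group that, unlike an aryl carboxylate, survives i-Bu2AlH as well as AcCl, fluoride and BF3·OEt2, and that as an acceptor para to C2 tames the later chloro ether and shuts off quinone methide formation in the Lewis acid step.

**Step 5**
Reactants: 8 4-formyl-2,6-dimethoxyphenyl 4-methylbenzenesulfonate; 9 (trimethylsilyl)methanol
Product: 10 4-{bis[(trimethylsilyl)methoxy]methyl}-2,6-dimethoxyphenyl 4-methylbenzenesulfonate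
Conditions: 9 (2.5 equiv), TsOH·H2O (1 mol %), toluene, reflux through 4 Å sieves; Et3N quench
Reagents that add atoms: none
Why: Acid-catalysed acetalisation of a fairly electron-poor aryl aldehyde with a primary alcohol is driven to completion by removal of water.

**Step 6**
Reactants: 10 4-{bis[(trimethylsilyl)methoxy]methyl}-2,6-dimethoxyphenyl 4-methylbenzenesulfonate
Product: 11 4-{chloro[(trimethylsilyl)methoxy]methyl}-2,6-dimethoxyphenyl 4-methylbenzenesulfonate (racemic at the C–Cl carbon)
Conditions: AcCl (1.2 equiv), ZnCl2 (1 mol %), CH2Cl2, 0 °C to rt; volatiles off at 0.1 mbar, used crude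
Reagents that add atoms: acetyl chloride, CC(=O)Cl
Why: Zinc-halide-catalysed exchange between an acetal and an acyl chloride is the standard anhydrous route to alpha-chlorobenzyl ethers, it avoids the water that forms when aldehyde, alcohol and HCl are combined directly, and the C–Cl centre is erased in step 7.

**Step 7**
Reactants: 6 (5R)-5-(3,4,5-trimethoxyphenyl)furan-2(5H)-one; 11 4-{chloro[(trimethylsilyl)methoxy]methyl}-2,6-dimethoxyphenyl 4-methylbenzenesulfonate
Product: 13 (1R,2R,5S,6R)-2-[3,5-dimethoxy-4-(tosyloxy)phenyl]-6-(3,4,5-trimethoxyphenyl)-3,7-dioxabicyclo[3.3.0]octan-8-one, via aryl carbonyl ylide 12 (not isolated)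
Conditions: 11 (2.5 equiv), CsF (3 equiv, flame-dried, added in portions), 4 Å sieves, MeCN, 0 °C to rt, Ar
Reagents that add atoms: none
Why: Fluoride attacks silicon while chloride leaves the benzylic carbon (1,3-elimination), which frees the 4-pi-electron ylide 12 with its aryl group in the outer (E) position, and 12 adds in one concerted suprafacial event across the electron-poor C1=C5 bond of 6. The closest known reaction type is the (3+2) cycloaddition of non-stabilised carbonyl ylides, made by CsF-induced desilylation of 1-chloroalkyl (trimethylsilyl)methyl ethers, to acrylates, maleates, enones and similar acceptors. Ring A closes by intermolecular cycloaddition with C1–C2 and C4–C5 formed together, and the fusion can only be cis because the alkene is held Z inside ring B. C5 and C1 are set by approach of the dipole to the face of 6 opposite the C6 aryl group, which leaves that aryl exo, and C2 is set by the E geometry of 12 together with an exo transition state in which ring B lies away from O3 and from the ylide aryl group, so that this aryl ends up trans to C8. The step needs C4-to-C5 regiochemistry, which the polarisation ArCH=O(+)–CH2(−) (nucleophilic CH2 end to the beta-carbon) and the smaller bulk of the CH2 end next to C6 both favour. It also needs the C6–H of 6, which is benzylic and vinylogously acidic, to stay untouched, hence 11 is kept in excess over the sparingly soluble CsF so that fluoride is consumed at silicon; any C2 epimer is removed at this stage by chromatography or crystallisation.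

**Step 8**
Reactants: 13 (1R,2R,5S,6R)-2-[3,5-dimethoxy-4-(tosyloxy)phenyl]-6-(3,4,5-trimethoxyphenyl)-3,7-dioxabicyclo[3.3.0]octan-8-one
Product: 14 (1R,2R,5S,6R)-2-[3,5-dimethoxy-4-(tosyloxy)phenyl]-6-(3,4,5-trimethoxyphenyl)-3,7-dioxabicyclo[3.3.0]octan-8-ol (anomer mixture at C8)
Conditions: i-Bu2AlH (1.2 equiv), CH2Cl2, −78 °C; aq potassium sodium tartrate
Reagents that add atoms: none
Why: Partial reduction of a gamma-lactone stops at the lactol because the aluminium hemiacetal is stable at −78 °C, the aryl sulfonate and the ethers are inert, and the C8 anomer mixture is of no consequence since C8 becomes CH2.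

**Step 9**
Reactants: 14 (1R,2R,5S,6R)-2-[3,5-dimethoxy-4-(tosyloxy)phenyl]-6-(3,4,5-trimethoxyphenyl)-3,7-dioxabicyclo[3.3.0]octan-8-ol
Product: 16 (1S,2R,5S,6R)-2-[3,5-dimethoxy-4-(tosyloxy)phenyl]-6-(3,4,5-trimethoxyphenyl)-3,7-dioxabicyclo[3.3.0]octane, via bicyclic oxocarbenium ion 15 (not isolated)
Conditions: Et3SiH (3 equiv), BF3·OEt2 (1.5 equiv), CH2Cl2, −78 to −40 °C; Et3N, then aq NaHCO3 at −40 °C
Reagents that add atoms: none
Why: Ionic hydrogenation of a lactol (Kursanov–Parnes type) works because the hemiacetal ionises to 15 far faster than a dialkyl benzylic ether at low temperature, excess silane traps 15 at once, the tosylate keeps C2 from ionising, and no stereocentre is made or broken.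

**Step 10**
Reactants: 16 (1S,2R,5S,6R)-2-[3,5-dimethoxy-4-(tosyloxy)phenyl]-6-(3,4,5-trimethoxyphenyl)-3,7-dioxabicyclo[3.3.0]octane
Product: 17 4-[(1S,2R,5S,6R)-6-(3,4,5-trimethoxyphenyl)-3,7-dioxabicyclo[3.3.0]octan-2-yl]-2,6-dimethoxyphenol (target)
Conditions: Mg turnings (10 equiv), MeOH, rt, ultrasound; aq NH4Cl
Reagents that add atoms: none
Why: Reductive S–O cleavage of an aryl tosylate by electron transfer from Mg in MeOH frees the phenol at room temperature without acid, so neither benzylic ether centre can epimerise once the donor phenol is unmasked.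

**Compound list**
1 | 3,4,5-trimethoxybenzaldehyde | COc1cc(C=O)cc(OC)c1OC | starting material
2 | vinylmagnesium bromide | C=C[Mg]Br | starting material
3 | rac-1-(3,4,5-trimethoxyphenyl)prop-2-en-1-ol | C=CC(O)c1cc(OC)c(OC)c(OC)c1 | intermediate
4 | vinyl acrylate | C=CC(=O)OC=C | starting material
5 | (1R)-1-(3,4,5-trimethoxyphenyl)prop-2-en-1-yl prop-2-enoate | C=CC(=O)O[C@H](C=C)c1cc(OC)c(OC)c(OC)c1 | intermediate
6 | (5R)-5-(3,4,5-trimethoxyphenyl)furan-2(5H)-one | O=C1C=C[C@H](c2cc(OC)c(OC)c(OC)c2)O1 | intermediate
7 | syringaldehyde | COc1cc(C=O)cc(OC)c1O | starting material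
8 | 4-formyl-2,6-dimethoxyphenyl 4-methylbenzenesulfonate | Cc1ccc(cc1)S(=O)(=O)Oc1c(OC)cc(C=O)cc1OC | intermediate
9 | (trimethylsilyl)methanol | C[Si](C)(C)CO | starting material
10 | 4-{bis[(trimethylsilyl)methoxy]methyl}-2,6-dimethoxyphenyl 4-methylbenzenesulfonate | Cc1ccc(cc1)S(=O)(=O)Oc1c(OC)cc(cc1OC)C(OC[Si](C)(C)C)OC[Si](C)(C)C | intermediate
11 | 4-{chloro[(trimethylsilyl)methoxy]methyl}-2,6-dimethoxyphenyl 4-methylbenzenesulfonate (racemic) | Cc1ccc(cc1)S(=O)(=O)Oc1c(OC)cc(cc1OC)C(Cl)OC[Si](C)(C)C | intermediate
12 | (E)-carbonyl ylide ArCH=O(+)–CH2(−), Ar = 3,5-dimethoxy-4-(tosyloxy)phenyl (not isolated) | Cc1ccc(cc1)S(=O)(=O)Oc1c(OC)cc(cc1OC)/C=[O+]/[CH2-] | intermediate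
13 | (1R,2R,5S,6R)-2-[3,5-dimethoxy-4-(tosyloxy)phenyl]-6-(3,4,5-trimethoxyphenyl)-3,7-dioxabicyclo[3.3.0]octan-8-one | Cc1ccc(cc1)S(=O)(=O)Oc1c(OC)cc(cc1OC)[C@@H]1OC[C@@H]2[C@H]1C(=O)O[C@H]2c1cc(OC)c(OC)c(OC)c1 | intermediate
14 | (1R,2R,5S,6R)-lactol, 8-ol of 13, anomer mixture | Cc1ccc(cc1)S(=O)(=O)Oc1c(OC)cc(cc1OC)[C@@H]1OC[C@@H]2[C@H]1C(O)O[C@H]2c1cc(OC)c(OC)c(OC)c1 | intermediate
15 | bicyclic oxocarbenium ion, O7=C8H(+) (not isolated) | Cc1ccc(cc1)S(=O)(=O)Oc1c(OC)cc(cc1OC)[C@@H]1OC[C@@H]2[C@H]1C=[O+][C@H]2c1cc(OC)c(OC)c(OC)c1 | intermediate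
16 | (1S,2R,5S,6R)-2-[3,5-dimethoxy-4-(tosyloxy)phenyl]-6-(3,4,5-trimethoxyphenyl)-3,7-dioxabicyclo[3.3.0]octane | Cc1ccc(cc1)S(=O)(=O)Oc1c(OC)cc(cc1OC)[C@@H]1OC[C@@H]2[C@H]1CO[C@H]2c1cc(OC)c(OC)c(OC)c1 | intermediate
17 | 4-[(1S,2R,5S,6R)-6-(3,4,5-trimethoxyphenyl)-3,7-dioxabicyclo[3.3.0]octan-2-yl]-2,6-dimethoxyphenol | COc1cc([C@@H]2OC[C@@H]3[C@H]2CO[C@H]3c2cc(OC)c(OC)c(OC)c2)cc(OC)c1O | target

**Total step count:** 10. **Longest linear sequence:** 7 steps (1 → 3 → 5 → 6 → 13 → 14 → 16 → 17, or equally 7 → 8 → 10 → 11 → 13 → 14 → 16 → 17).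

**Steps most likely to fail**

**Step 7.** Three things may go wrong.
- The short-lived ylide may be lost faster than it adds to a 1,2-disubstituted alkene, through self-reaction, closure to the epoxide, or capture by aldehyde freed through hydrolysis.
- The exo/endo preference at C2 may be low.
- Fluoride may deprotonate C6–H of the butenolide and so erode the enantiomeric purity.

A late acid equilibration is no remedy, for the reason given in the overview.

The fallback gives up the cycloaddition and uses the hidden symmetry of the skeleton: the target is the mono-methyl ether of a C2-symmetric bis-phenol. It sets out from 7. Wittig olefination with Ph3P=CHCO2Et in toluene gives ethyl sinapate F1, and i-Bu2AlH in toluene reduces it to sinapyl alcohol F2. Oxidative beta–beta coupling (laccase, O2, acetate buffer/MeCN) should give racemic syringaresinol F3. In this coupling both rings close by 5-exo attack of the CH2OH groups on the bis-quinone methide, and both aryl groups come out exo. Preparative chromatography on a cellulose tris(3,5-dimethylphenylcarbamate) phase separates (1S,2R,5S,6R)-syringaresinol F4. One equivalent of MeI with K2CO3 in acetone then alkylates one of the two homotopic phenols. Unreacted F4 is recycled and the diether is removed. This fallback comes back to the route at 17.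

**Step 9.** The Lewis acid may ionise more than the lactol. In the oxocarbenium ion the O7–C6 bond is benzylic to an electron-rich ring and may open reversibly. That would epimerise C6 or lead to reductive ring opening.

The fallback avoids Lewis acid and sets out from 13. LiBH4 in THF (0 °C to rt) opens ring B to the C8/C6 diol F5. MsCl (1.05 equiv) and Et3N in CH2Cl2 at −20 °C should sulfonylate only the primary C8 hydroxyl and give the primary mesylate F6. On warming, F6 closes by 5-exo-tet displacement by the C6 hydroxyl. The C6–O bond is never broken, so its configuration is kept. This fallback comes back at 16.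

**Step 6.** The chloro ether may be lost during concentration by hydrolysis or by dealkylative collapse back to the aldehyde. Residual acyl chloride and acetate may also be carried into the fluoride step.

The fallback does without an isolated halide and sets out from 10. Me3SiOSO2CF3 (1 equiv) in CH2Cl2/MeCN at −40 °C ionises the acetal to the (trimethylsilyl)methyl oxocarbenium triflate F7. Addition of 6 and CsF to the same flask then removes the silyl group. This is the oxygen counterpart of the iminium-salt desilylation route to azomethine ylides. The fallback comes back at ylide 12 and hence at 13.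

**Further compounds**
F1 | step 7 | ethyl sinapate | CCOC(=O)/C=C/c1cc(OC)c(O)c(OC)c1
F2 | step 7 | sinapyl alcohol | OC/C=C/c1cc(OC)c(O)c(OC)c1
F3 | step 7 | racemic syringaresinol (exo,exo; both enantiomers written) | COc1cc(cc(OC)c1O)[C@@H]1OC[C@@H]2[C@H]1CO[C@H]2c1cc(OC)c(O)c(OC)c1.COc1cc(cc(OC)c1O)[C@H]1OC[C@H]2[C@@H]1CO[C@@H]2c1cc(OC)c(O)c(OC)c1
F4 | step 7 | (1S,2R,5S,6R)-syringaresinol | COc1cc(cc(OC)c1O)[C@@H]1OC[C@@H]2[C@H]1CO[C@H]2c1cc(OC)c(O)c(OC)c1
F5 | step 9 | C8/C6 diol from reductive opening of ring B of 13 (C1, C2, C5, C6 unchanged) | Cc1ccc(cc1)S(=O)(=O)Oc1c(OC)cc(cc1OC)[C@@H]1OC[C@@H]([C@@H](O)c2cc(OC)c(OC)c(OC)c2)[C@H]1CO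
F6 | step 9 | primary (C8) mesylate of F5 | Cc1ccc(cc1)S(=O)(=O)Oc1c(OC)cc(cc1OC)[C@@H]1OC[C@@H]([C@@H](O)c2cc(OC)c(OC)c(OC)c2)[C@H]1COS(C)(=O)=O
F7 | step 6 | (trimethylsilyl)methyl oxocarbenium triflate of aldehyde 8 | Cc1ccc(cc1)S(=O)(=O)Oc1c(OC)cc(cc1OC)C=[O+]C[Si](C)(C)C.[O-]S(=O)(=O)C(F)(F)F
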